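The runs were computed on assumed constants; the scatter is artificial.

I take the late slopes of the two earlier runs as my evidence and leave the lag aside.

| flask | L | E | remark | time |
|---|---|---|---|---|
| north | 0.30 M | 47 mM (held) | the very flask that is asked about, followed so far |  |
| south-west | 0.60 M | 47 mM (held) | run made earlier |  |
| flask | 0.30 M | 47 mM (held) |  | 2.0 h |

| run | time / min | X / % |
|---|---|---|
| north | 3.00 | 0.4 |
| north | 10.0 | 1.6 |
| north | 15.0 | 0.8 |
| north | 25.0 | 3.3 |
| north | 40.0 | 5.5 |
| north | 50.0 | 7.5 |
| north | 60.0 | 9.2 |
| south-west | 6.00 | 0 |
| south-west | 15.0 | 1.9 |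
| south-west | 20.0 | 2.1 |
| south-west | 30.0 | 2.3 |
| south-west | 40.0 | 3.9 |
| south-west | 50.0 | 5.7 |

(readings scatter by 0.5 percentage points)

- the X standing at 2.0 h, as a percentage of the L charged
- the change that raises the amount of X at 2.0 h, in percent of the L charged most ("none" if none brings more than 2 percentage points) (oak / alder / none)
- amount of X at 2.0 h, in percent of the L charged, after oak

- oak: doubling the transfer coefficient of E, all else as stated
- alder: doubling the saturation concentration of E, all else as stated

- at the start none of Z is dissolved
- on the list of suspects stand: E <-> Z; L + Z <-> X; Z + X -> D; L -> G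

From 25.0 min on, the north readings give X made at 0.506 mM/min. With twice the L, the south-west run reads 0.720 mM/min from 20.0 min on, a ratio of 1.42. I suppose uptake of E and use of Z in series, with Z steady. Then the ratio is two divided by (two minus f), where f is the filled fraction, the steady [Z] as a share of saturation, and the reading gives 59.5%. Doubling the transfer then multiplies the rate by two divided by (one plus f), or 1.25, while doubling saturation doubles it, so I choose alder.

Extended straight, the north slope gives 19.3%. I put that back in: reckoned as the charge minus X, mean L in the second hour comes to 0.915 of its value in the slope window, which gives 18.5%, and 23.1% after oak.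

The weak link is the short south-west slope. Taken from 15.0 min on, it reads 0.651 mM/min, so f falls to 44.7% and the oak factor rises to 1.38, still below alder's.

The forecast gives 18.3%, 22% after oak, and alder, since “Doubling saturation roughly doubles the rate”. My figures stand slightly higher.

The flask gives 16.2%, 20.9% after oak, and alder as best, gaining 12 percentage points against 4.6 points for oak.

    E ⇌ Z, rate k1*(csat - [Z]) (kL = 4.48 × 10⁻⁴ /s)
    L + Z ⇌ X (K = 9.00 /M, k = 0.00250 /M/s)
    Z + X → D (k = 4.42 × 10⁻⁴ /M/s)
    L → G (k = 1.37 × 10⁻⁶ /s)

In this flask [Z] is not steady: it climbs from 48.6% of saturation at 1.00 h to 64.5% at 2.00 h, while the f read from the slopes stands at 59.5%. On the oak flask, 1.25 times 16.2% gives 20.2%, beside its 20.9%. Two things, each a part of the reason, act together to hold X in this flask at 16.2% after 2.00 h: without the resistance to uptake it reaches 26.2%, and without the back run from X to L + Z it reaches 24.8%.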